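Numbering used throughout: eudesmane numbering for the terpene carbons (C15 is the carbon on C4, C11 the carbinol carbon on C7) and C1′ for the benzylic carbon. Compound numbers are those of the steps below.

## The problem

The target (22) is a trans-fused eudesmane whose C1 carries, equatorially, a CH(aryl)(isobutyl) unit; the aryl group is a 3,5-diformylphloroglucinol. Six stereocentres have to be correct. C5, C7 and C10 define ring B and the ring fusion and can steer ring A. C4 is a tertiary carbinol whose axial methyl is 1,3-diaxial to the C10 methyl, so it can be reached by attack on a C4 exocyclic alkene from the face away from that methyl. C1 lies next to the quaternary C10, and C1′ lies outside the rings where no conformational bias of the decalin reaches it, so C1′ has to come from a reagent. The C1–C1′ bond joins a neopentyl-type carbon to a doubly ortho-substituted benzylic carbon and is the most congested bond in the molecule. The two tertiary alcohols (C4, C11) ionise under strong acid and the formylated phloroglucinol is acidic, chelating and easily oxidised, so the phenols are kept as methyl ethers and the formyl groups are introduced only after all Lewis-acid, radical, peracid and hydride chemistry is over. The enabling feature is that ring B with C5, C7, C10 and the C11 carbinol is the cyclohexane of (−)-elemol (1): its C5 isopropenyl group already holds C4, C3 and C15, its C10 vinyl group holds C1 and C2, and ring A lacks only the C2–C3 bond. With C2 as an aldehyde, the isopropenyl group is an ene unit tethered through its central carbon, which is the arrangement for a Type 2 carbonyl-ene closure that leaves a C4 methylene.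

## Retrosynthesis

Unmasking last (22 ⇒ 21 ⇒ 20 ⇒ 18 ⇒ 17). The three O–CH3 bonds, the O–Si bond and the two aryl–CHO bonds are cut first. Formyl groups or free phenols would not survive the Lewis acids, stannane, peracid and LiAlH4 used earlier. The symmetrical 2,4,6-trimethoxyphenyl ring of 17 is inert to all of them and has two equivalent C–H positions, each between two methoxy groups. The forward reactions must install two formyl groups without acid: bromination to 18, then bromine–lithium exchange and DMF to 20. Fluoride then frees the C11 carbinol (21) and a thiolate cleaves the methyl ethers, each of which is ortho to a formyl group.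

C4 carbinol (17 ⇒ 16 ⇒ 15). The C15–H and C4–O bonds are traced back to the exocyclic alkene of 15. Adding a methyl nucleophile to a C4 ketone would come from the equatorial side and give the C4 epimer. Epoxidation of the methylene from the α face, away from the axial C10 methyl, followed by hydride opening of epoxide 16 at C15, gives the axial methyl and equatorial hydroxyl. Compound 15 has one stereocentre fewer.

C2 oxygen (15 ⇒ 14 ⇒ 13). A hydroxyl group is put back on C2 so that ring A can be opened at C2–C3. Its forward removal should not pass through the C2 ketone, because the 4(15)-alkene would move into conjugation. Radical deoxygenation of thiocarbonyl derivative 14 leaves C1 and the alkene untouched.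

Ring A, the key cut (13 ⇒ 12): C2–C3. Cutting C2–C3 of homoallylic alcohol 13 gives aldehyde 12, with C2 as a formyl group on C1 and C3, C4, C15 as an isopropenyl group on C5. The neighbouring cuts (C1–C10, C4–C5) would break bonds to ring B carbons that 1 supplies already joined, and would require a quaternary or ring-fusion centre to be made anew. Compound 12 is monocyclic and its three ring stereocentres are those of 1. The forward reaction has to form one bond and place the alkene exocyclic; the trans fusion is fixed by the equatorial substituents at C5 and C10.

Side chain (12 ⇒ 4 + 10): C1–C1′. The bond between the aldehyde α-carbon and the benzylic carbon is cut to silyl enol ether 4 and the tricarbonylchromium-complexed benzylic acetate 10.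
- The neighbouring option is aldol condensation of aldehyde 3 with an aliphatic aldehyde followed by aryl cuprate addition to the enal. It requires a crossed aldol between two enolisable aldehydes and addition of a doubly ortho-substituted arylcopper reagent to a trisubstituted enal. It offers no control of C1′, and C1 would be set by protonation, for which the steric model used here for alkylation predicts the opposite configuration.
- Complex 10 brings the C1′ configuration in from a small molecule and transfers it with retention. Enol ether 4 has only to choose a face, and the adjacent C10 stereocentre is placed to direct that.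
- Attaching the chain before ring closure also avoids alkylating a ring A ketone at C1 in competition with C3.

Terpene fragment (4 ⇒ 3 ⇒ 2 ⇒ 1). Functional-group changes only: enol ether 4 from aldehyde 3, the aldehyde from anti-Markovnikov oxidation of the vinyl group of silyl ether 2, and 2 from 1. No C–C bond and no stereocentre is made.

Aryl fragment (10 ⇒ 9 ⇒ 8 ⇒ 7 ⇒ 5 + 6). Acetate and metal are removed (9, 8), the carbinol is traced to ketone 7 by asymmetric reduction, and the aryl–CO bond is cut to 1,3,5-trimethoxybenzene (5) and isovaleryl chloride (6). Because the ring is symmetrical, complexation creates no further stereo element.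

## Roads not taken

Alternative 1: Ring B is built last. C9–C10 and C5–C6 are cut, leaving a 4-substituted 3-methylcyclohexenone A1 that already carries the C1/C1′ side chain. Forward, vinylmagnesium bromide A2 with CuBr·SMe2 would add to C10 anti to the C1 substituent, and the C5 enolate would be trapped with prenyl bromide A3 to give ketone A4. Ring B would then be closed between the vinyl and prenyl termini (C7–C8).
- Merits: two C–C bonds, the quaternary C10 and C5 are made in one flask. The plan is independent of the terpene pool, so either enantiomer and ring B analogues are accessible. No surplus oxygen has to be removed from ring A.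
- Weak points: A1 must be made as one stereoisomer at C1 and C1′ with no ring system to help, so the hardest problem is only moved to the start. The conjugate addition must create a quaternary centre beside the carbon bearing the bulky side chain. Axial alkylation of the C5 enolate anti to the axial C10 methyl would put the prenyl group on the wrong face, so C5 would need equilibration. C7 and the C11 carbinol arise during closure of ring B from an open chain. The C4 ketone of A4 would still need a methylenation, epoxidation and hydride sequence, since a methyl nucleophile adds equatorially.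
- Comparison: A4 is more convergent and spends nothing on a C2 oxygen, whereas the chosen plan spends steps 10 and 11 on it. Against that, the chosen plan takes C5, C7, C10 and the C11 carbinol from 1 and has only three stereocentres left to make.

Alternative 2: The C1–C10 bond is made by dearomatisation. A para-cresol A5 carries C4 (as a ketal), C3, C2 and an allylic carbonate on its meta position. With [Ir(cod)Cl]2 and a chiral phosphoramidite, the phenolate para carbon would attack the substituted end of the activated allyl unit, closing ring A to the fused cross-conjugated dienone A6 with C10 and C1 set together.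
- Merits: the step is catalytic and enantioselective, makes the most hindered ring bond and two adjacent stereocentres from a flat arene, and needs no stoichiometric chiral material. In this it is better than the chosen plan, which depends on a natural product of one absolute configuration.
- Weak points: the vinyl group of A6 must become CH(aryl)CH2CH(CH3)2, so C1′ would be created late, by two-fold functionalisation of a terminal alkene beside C1 and C10, with no controlling element within reach. Ring B arrives as a chlorodienone that must be reduced to the trans fusion (C5), dechlorinated and converted at C7 into the equatorial carbinol. Fused-ring formation from a meta tether is less documented than spirocyclisation from a para tether.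
- Comparison: the chosen plan sets C1′ by a stereospecific substitution before the ring is closed and takes ring B ready-made, and these are the two tasks on which alternative 2 would spend most of its steps.

Alternative 3: The C10–methyl bond is cut. A ring A enone A7 (C1=C10, C2 ketone, side chain on C1, ring B from the pool) would be irradiated with allene A8. The [2+2] cycloaddition would join the allene CH2 to C10 anti to H5 and the central carbon to C1, giving methylenecyclobutane A9. Ozonolysis, retro-Claisen opening and excision of two carbons would leave the angular methyl and a hydrogen on C1.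
- Merits: enone–allene photocycloaddition tolerates a fully substituted β-carbon and its facial sense is reliable, so it is the strongest of the four plans at making the quaternary C10 in a crowded setting. The side chain position is fixed by the enone.
- Weak points: the chromophore is a tetrasubstituted enone whose α-substituent carries an electron-rich arene, a likely quencher of the excited enone. Two of the three carbons added must be removed again. C1 is quaternary in A9 and receives its final configuration only by protonation after fragmentation. In A7 and A9, C4 is an unsubstituted methylene remote from the C2 carbonyl, so C15 and the C4 hydroxyl would still have to be introduced.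
- Comparison: the chosen plan receives the angular methyl from 1 and C4/C15 from the isopropenyl group. Alternative 3 is ahead only in not depending on a Lewis-acid ring closure in the presence of the arene; the chosen plan answers that risk with an allylmetal closure of the same bond, described after the route.

Key step: step 9

Remark on the chemistry: enol ether 4 is drawn as the (Z) isomer and alcohol 13 as the 2β epimer. Neither the enol ether geometry nor the C2 configuration survives into 15, so the route does not depend on either assignment.

## Route

Step 1
Reactants: 1 (−)-elemol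
Product: 2 (−)-elemol triethylsilyl ether (C11–OSiEt3)
Conditions: TESOTf, 2,6-lutidine, CH2Cl2, −78 → 0 °C
Reagents that add atoms: triethylsilyl trifluoromethanesulfonate, CC[Si](CC)(CC)OS(=O)(=O)C(F)(F)F
Why: Silyl triflate silylation of a tertiary alcohol; the ether keeps the carbinol from ionising or bridging to C4 under the Lewis acids used later, and no stereocentre is touched.

Step 2
Reactants: 2 (−)-elemol triethylsilyl ether
Product: 3 2-[(1S,2S,4R)-1-methyl-2-(prop-1-en-2-yl)-4-[2-(triethylsilyloxy)propan-2-yl]cyclohexyl]acetaldehyde (C1 = CH2, C2 = CHO)
Conditions: PdCl2(PhCN)2 (cat.), CuCl2·2H2O (cat.), AgNO2 (cat.), O2 (1 atm), t-BuOH/MeNO2 (15:1), rt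
Reagents that add atoms: dioxygen, O=O
Why: Nitrite-modified (aldehyde-selective) Wacker oxidation puts oxygen on the terminal carbon of a monosubstituted alkene, and the quaternary C10 reinforces that sense; the 1,1-disubstituted isopropenyl group is a poor substrate for divalent palladium and should remain.

Step 3
Reactants: 3 aldehyde
Product: 4 (Z)-tert-butyldimethylsilyl enol ether of 3 (C10–CH=CH–OSi)
Conditions: Et3N, then TBSOTf, CH2Cl2, −78 → 0 °C
Reagents that add atoms: tert-butyldimethylsilyl trifluoromethanesulfonate, CC(C)(C)[Si](C)(C)OS(=O)(=O)C(F)(F)F
Why: Soft enolisation of an aldehyde with silyl triflate and amine; the amine is present in excess before the triflate so that the activated aldehyde is deprotonated rather than attacked by the isopropenyl group.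

Step 4
Reactants: 5 1,3,5-trimethoxybenzene; 6 isovaleryl chloride
Product: 7 3-methyl-1-(2,4,6-trimethoxyphenyl)butan-1-one
Conditions: AlCl3, CH2Cl2, −10 → 0 °C
Reagents that add atoms: none
Why: Friedel–Crafts acylation of a strongly activated symmetrical arene; the ketone deactivates the ring against a second acylation and the low temperature avoids ortho demethylation.

Step 5
Reactants: 7 aryl ketone
Product: 8 (R)-3-methyl-1-(2,4,6-trimethoxyphenyl)butan-1-ol
Conditions: (S)-2-methyl-CBS-oxazaborolidine (cat.), BH3·SMe2, THF, 0 °C → rt
Reagents that add atoms: none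
Why: Corey–Bakshi–Shibata reduction of an aryl alkyl ketone; with the twisted 2,6-dimethoxyaryl group as the large substituent and the CH2-branched chain as the small one, the (S)-catalyst should deliver hydride to give the (R)-carbinol, which is the C1′ stereocentre.

Step 6
Reactants: 8 (R)-benzylic alcohol
Product: 9 tricarbonyl[η6-(R)-3-methyl-1-(2,4,6-trimethoxyphenyl)butan-1-ol]chromium
Conditions: Cr(CO)6, n-Bu2O/THF (10:1), reflux, argon, dark
Reagents that add atoms: hexacarbonylchromium, [C-]#[O+].[C-]#[O+].[C-]#[O+].[C-]#[O+].[C-]#[O+].[C-]#[O+].[Cr]
Why: Thermal arene complexation by ligand exchange, favoured by the electron-rich ring; the two ring faces are equivalent, so one complex forms and the carbinol centre is unaffected.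

Step 7
Reactants: 9 alcohol complex
Product: 10 tricarbonyl[η6-(R)-3-methyl-1-(2,4,6-trimethoxyphenyl)butyl acetate]chromium
Conditions: Ac2O, pyridine, DMAP (cat.), CH2Cl2, 0 °C → rt
Reagents that add atoms: acetic anhydride, CC(=O)OC(C)=O
Why: DMAP-catalysed acetylation; only the O–H bond reacts, so the benzylic configuration is retained.

Step 8
Reactants: 4 silyl enol ether; 10 acetate complex
Product: 12 (2S,3S)-5-methyl-2-[(1R,2S,4R)-1-methyl-2-(prop-1-en-2-yl)-4-[2-(triethylsilyloxy)propan-2-yl]cyclohexyl]-3-(2,4,6-trimethoxyphenyl)hexanal (C1 S, C1′ S), via tricarbonylchromium-bound aldehyde 11 (not isolated)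
Conditions: BF3·OEt2, CH2Cl2, −78 → −40 °C; then air, sunlight, Et2O, rt
Reagents that add atoms: none
Why: SN1 substitution of a tricarbonylchromium-complexed benzylic acetate by a silyl enol ether, a reaction type known to go with retention: acetate leaves anti to the metal and the nucleophile enters from the same exo face before the cation can rotate, so (R)-10 should give (S)-C1′. C1 is set by the enol ether: with the C10 methyl eclipsing the enol double bond, attack anti to the C5 branch that carries the isopropenyl group gives the (1S) centre; a C1 epimer would be separable here and could be re-equilibrated with an amine base. Air and light then release the arene from 11.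

Step 9
Reactants: 12 seco-aldehyde
Product: 13 (1′S)-1β-[3-methyl-1-(2,4,6-trimethoxyphenyl)butyl]-11-(triethylsilyloxy)-5α-eudesm-4(15)-en-2β-ol
Conditions: Me2AlCl (2.5 equiv), CH2Cl2, −78 → −20 °C; then 1 M HCl, 0 °C
Reagents that add atoms: none
Why: Me2AlCl binds the aldehyde oxygen; the terminal carbon C3 of the isopropenyl group bonds to C2 while a hydrogen of the C15 methyl passes to oxygen through a six-membered array, and the methyl–aluminium bonds consume any proton set free, which suppresses chloride adducts and alkene migration. The closest known reaction type is the Me2AlCl-promoted Type 2 intramolecular carbonyl-ene cyclisation of 6-methylhept-6-enals to 3-methylenecyclohexanols. Ring A closes as a six-membered chair, exo with respect to the carbonyl group and with both ene carbons (C3, C4) inside the new ring; since C10–C1 and C5–C4 are equatorial bonds of ring B, fixed by 1, only the trans-decalin can form. The one new stereocentre, C2, is set by the geometry of hydrogen transfer: oxygen must be axial (β) to reach a C15 hydrogen, which gives the 2β-alcohol; this centre is deleted in step 11, so its sense is not critical. The step needs the exocyclic alkene, which is secured because H5 lies on the α face out of reach of the β oxygen and leaves the C15 hydrogens as the only transferable ones. It needs retention at C1, favoured by the low temperature and by the (1S) epimer fitting the chair with its side chain equatorial. It needs chemoselectivity against the arene, whose nucleophilic ring carbons cannot reach C2 through an unstrained ring. Excess Lewis acid is used because three methoxy groups and the silyl ether compete for aluminium.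

Step 10
Reactants: 13 homoallylic alcohol
Product: 14 O-[(1′S)-1β-[3-methyl-1-(2,4,6-trimethoxyphenyl)butyl]-11-(triethylsilyloxy)-5α-eudesm-4(15)-en-2β-yl] 1H-imidazole-1-carbothioate
Conditions: 1,1′-thiocarbonyldiimidazole, DMAP (cat.), toluene, 90 °C
Reagents that add atoms: 1,1′-thiocarbonyldiimidazole, S=C(n1ccnc1)n1ccnc1
Why: Thiocarbonyl transfer to a secondary alcohol, the first half of a Barton–McCombie deoxygenation; the tertiary silyl ether, the alkene and the arene do not react.

Step 11
Reactants: 14 thiocarbonyl derivative
Product: 15 (1′S)-1β-[3-methyl-1-(2,4,6-trimethoxyphenyl)butyl]-11-(triethylsilyloxy)-5α-eudesm-4(15)-ene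
Conditions: Bu3SnH, AIBN (cat.), toluene, 110 °C
Reagents that add atoms: none
Why: Barton–McCombie radical deoxygenation; the C2 radical is reduced by the stannane faster than it can add to the C4 methylene (a reversible three-membered closure), and neither C1 nor the alkene position is disturbed as it would be by a route through the C2 ketone.

Step 12
Reactants: 15 exocyclic alkene
Product: 16 (1′S)-4α,15-epoxy-1β-[3-methyl-1-(2,4,6-trimethoxyphenyl)butyl]-11-(triethylsilyloxy)-5α-eudesmane (oxygen α, CH2 β)
Conditions: mCPBA (1.1 equiv), NaHCO3, CH2Cl2, −10 → 0 °C
Reagents that add atoms: 3-chloroperoxybenzoic acid, OOC(=O)c1cccc(Cl)c1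
Why: Prilezhaev epoxidation of a 1,1-disubstituted alkene; the axial C10 methyl is 1,3-diaxial to the β face of C4, so oxygen should arrive from the α (equatorial) side, as with the parent 4(15)-eudesmenes. Buffer, low temperature and a small excess protect the silyl ether and the electron-rich ring.

Step 13
Reactants: 16 epoxide
Product: 17 (1′S)-1β-[3-methyl-1-(2,4,6-trimethoxyphenyl)butyl]-11-(triethylsilyloxy)-5α-eudesman-4α-ol (4β-methyl)
Conditions: LiAlH4, THF, 0 °C → reflux
Reagents that add atoms: none
Why: SN2 hydride opening of the epoxide at its primary carbon C15 turns the β CH2 into the axial methyl and leaves the equatorial 4α-hydroxyl; the C4 configuration set in step 12 is carried through.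

Step 14
Reactants: 17 tertiary alcohol
Product: 18 (1′S)-1β-[1-(3,5-dibromo-2,4,6-trimethoxyphenyl)-3-methylbutyl]-11-(triethylsilyloxy)-5α-eudesman-4α-ol
Conditions: NBS (2.1 equiv), MeCN, 0 °C, dark
Reagents that add atoms: N-bromosuccinimide, O=C1CCC(=O)N1Br
Why: Electrophilic aromatic bromination at the two equivalent positions, each flanked by two methoxy groups; no alkene is left in the molecule and the conditions are neutral toward the carbinol and silyl ether.

Step 15
Reactants: 18 dibromide
Product: 20 (1′S)-1β-[1-(3,5-diformyl-2,4,6-trimethoxyphenyl)-3-methylbutyl]-11-(triethylsilyloxy)-5α-eudesman-4α-ol, via aryl dilithium alkoxide 19 (not isolated)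
Conditions: t-BuLi (5.5 equiv), THF, −78 °C; DMF, −78 → 0 °C; H2O
Reagents that add atoms: N,N-dimethylformamide, CN(C)C=O
Why: Bromine–lithium exchange followed by Bouveault-type formylation with DMF; the first equivalent of base only forms the C4 alkoxide, each aryllithium is stabilised by two ortho methoxy groups, and the aminoalkoxide adducts collapse to the aldehydes on hydrolysis without any acid.

Step 16
Reactants: 20 dialdehyde silyl ether
Product: 21 tri-O-methyl ether of the target
Conditions: HF·pyridine, pyridine, THF, 0 °C → rt
Reagents that add atoms: none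
Why: Fluoride cleavage of a triethylsilyl ether under buffered conditions that neither ionise the tertiary carbinols nor affect the aryl aldehydes.

Step 17
Reactants: 21 tri-O-methyl ether of the target
Product: 22 target
Conditions: NaSEt (excess), DMF, 120 °C; then 1 M HCl, 0 °C
Reagents that add atoms: none
Why: SN2 demethylation of aryl methyl ethers by thiolate; every methoxy group is ortho to a formyl group, which makes each phenoxide a good leaving group, and the basic medium leaves the tertiary alcohols intact; acidification returns the phenols.

## Compound list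

1 | (−)-elemol, 2-[(1R,3S,4S)-4-ethenyl-4-methyl-3-(prop-1-en-2-yl)cyclohexyl]propan-2-ol | C=C(C)[C@@H]1C[C@H](C(C)(C)O)CC[C@]1(C=C)C | starting material
2 | (−)-elemol triethylsilyl ether | C=C(C)[C@@H]1C[C@H](C(C)(C)O[Si](CC)(CC)CC)CC[C@]1(C=C)C | intermediate
3 | 2-[(1S,2S,4R)-1-methyl-2-(prop-1-en-2-yl)-4-[2-(triethylsilyloxy)propan-2-yl]cyclohexyl]acetaldehyde | C=C(C)[C@@H]1C[C@H](C(C)(C)O[Si](CC)(CC)CC)CC[C@]1(CC=O)C | intermediate
4 | (Z)-tert-butyldimethylsilyl enol ether of 3 | C=C(C)[C@@H]1C[C@H](C(C)(C)O[Si](CC)(CC)CC)CC[C@]1(/C=C\O[Si](C)(C)C(C)(C)C)C | intermediate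
5 | 1,3,5-trimethoxybenzene | COc1cc(OC)cc(OC)c1 | starting material
6 | isovaleryl chloride (3-methylbutanoyl chloride) | CC(C)CC(=O)Cl | starting material
7 | 3-methyl-1-(2,4,6-trimethoxyphenyl)butan-1-one | CC(C)CC(=O)c1c(OC)cc(OC)cc1OC | intermediate
8 | (R)-3-methyl-1-(2,4,6-trimethoxyphenyl)butan-1-ol | CC(C)C[C@@H](O)c1c(OC)cc(OC)cc1OC | intermediate
9 | tricarbonyl[η6-(R)-3-methyl-1-(2,4,6-trimethoxyphenyl)butan-1-ol]chromium (metal fragment written as separate components) | CC(C)C[C@@H](O)c1c(OC)cc(OC)cc1OC.[C-]#[O+].[C-]#[O+].[C-]#[O+].[Cr] | intermediate
10 | tricarbonyl[η6-(R)-3-methyl-1-(2,4,6-trimethoxyphenyl)butyl acetate]chromium | CC(C)C[C@@H](OC(C)=O)c1c(OC)cc(OC)cc1OC.[C-]#[O+].[C-]#[O+].[C-]#[O+].[Cr] | intermediate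
11 | tricarbonylchromium complex of aldehyde 12 (metal on the trimethoxyphenyl ring) | CC(C)C[C@H](c1c(OC)cc(OC)cc1OC)[C@H](C=O)[C@]1(C)CC[C@@H](C(C)(C)O[Si](CC)(CC)CC)C[C@H]1C(C)=C.[C-]#[O+].[C-]#[O+].[C-]#[O+].[Cr] | intermediate (not isolated)
12 | (2S,3S)-5-methyl-2-[(1R,2S,4R)-1-methyl-2-(prop-1-en-2-yl)-4-[2-(triethylsilyloxy)propan-2-yl]cyclohexyl]-3-(2,4,6-trimethoxyphenyl)hexanal | CC(C)C[C@H](c1c(OC)cc(OC)cc1OC)[C@H](C=O)[C@]1(C)CC[C@@H](C(C)(C)O[Si](CC)(CC)CC)C[C@H]1C(C)=C | intermediate
13 | (1′S)-1β-[3-methyl-1-(2,4,6-trimethoxyphenyl)butyl]-11-(triethylsilyloxy)-5α-eudesm-4(15)-en-2β-ol | CC(C)C[C@H](c1c(OC)cc(OC)cc1OC)[C@@H]1[C@H](O)CC(=C)[C@@H]2C[C@H](C(C)(C)O[Si](CC)(CC)CC)CC[C@]21C | intermediate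
14 | O-(2β-yl) 1H-imidazole-1-carbothioate of 13 | CC(C)C[C@H](c1c(OC)cc(OC)cc1OC)[C@@H]1[C@H](OC(=S)n3ccnc3)CC(=C)[C@@H]2C[C@H](C(C)(C)O[Si](CC)(CC)CC)CC[C@]21C | intermediate
15 | (1′S)-1β-[3-methyl-1-(2,4,6-trimethoxyphenyl)butyl]-11-(triethylsilyloxy)-5α-eudesm-4(15)-ene | CC(C)C[C@H](c1c(OC)cc(OC)cc1OC)[C@@H]1CCC(=C)[C@@H]2C[C@H](C(C)(C)O[Si](CC)(CC)CC)CC[C@]21C | intermediate
16 | 4α,15-epoxide of 15 (oxygen α, CH2 β) | CC(C)C[C@H](c1c(OC)cc(OC)cc1OC)[C@@H]1CC[C@]3(CO3)[C@@H]2C[C@H](C(C)(C)O[Si](CC)(CC)CC)CC[C@]21C | intermediate
17 | (1′S)-1β-[3-methyl-1-(2,4,6-trimethoxyphenyl)butyl]-11-(triethylsilyloxy)-5α-eudesman-4α-ol | CC(C)C[C@H](c1c(OC)cc(OC)cc1OC)[C@@H]1CC[C@@](C)(O)[C@@H]2C[C@H](C(C)(C)O[Si](CC)(CC)CC)CC[C@]21C | intermediate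
18 | 3,5-dibromo-2,4,6-trimethoxyphenyl analogue of 17 | CC(C)C[C@H](c1c(OC)c(Br)c(OC)c(Br)c1OC)[C@@H]1CC[C@@](C)(O)[C@@H]2C[C@H](C(C)(C)O[Si](CC)(CC)CC)CC[C@]21C | intermediate
19 | lithium C4-alkoxide of the 3,5-dilithio-2,4,6-trimethoxyphenyl analogue of 17 | CC(C)C[C@H](c1c(OC)c([Li])c(OC)c([Li])c1OC)[C@@H]1CC[C@@](C)(O[Li])[C@@H]2C[C@H](C(C)(C)O[Si](CC)(CC)CC)CC[C@]21C | intermediate (not isolated)
20 | 3,5-diformyl-2,4,6-trimethoxyphenyl analogue of 17 | CC(C)C[C@H](c1c(OC)c(C=O)c(OC)c(C=O)c1OC)[C@@H]1CC[C@@](C)(O)[C@@H]2C[C@H](C(C)(C)O[Si](CC)(CC)CC)CC[C@]21C | intermediate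
21 | tri-O-methyl ether of the target | CC(C)C[C@H](c1c(OC)c(C=O)c(OC)c(C=O)c1OC)[C@@H]1CC[C@@](C)(O)[C@@H]2C[C@H](C(C)(C)O)CC[C@]21C | intermediate
22 | target, (1S,1′S,4R,5R,7R,10S) in eudesmane numbering | CC(C)C[C@H](c1c(O)c(C=O)c(O)c(C=O)c1O)[C@@H]1CC[C@@](C)(O)[C@@H]2C[C@H](C(C)(C)O)CC[C@]21C | target

## Step count and weakest steps

Total: 17 steps. Longest linear sequence: 14 steps (from 5 through steps 4–17); from 1 the sequence is 13 steps.

Step 9 (key step). The closure may be slowed because the Lewis acid is shared among the aldehyde, three methoxy groups and the silyl ether, and because the aluminated oxygen has to sit 1,3-diaxial to the C10 methyl. A slow ene reaction would then lose to methyl transfer from aluminium to the aldehyde or to enolisation that scrambles C1.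
Fallback: the same C2–C3 bond is made by an allylmetal addition instead of an ene reaction, setting out from 2.
- Ene-type allylic chlorination of the isopropenyl group (Ca(OCl)2, CO2, CH2Cl2/H2O, 0 °C; the vinyl group has no allylic hydrogen and is less nucleophilic) gives the allylic chloride F1.
- The conditions of steps 2, 3 and 8 then give the chloro aldehyde F2, its silyl enol ether F3 and, through the tricarbonylchromium-bound chloro aldehyde F4, the 15-chloro analogue of 12 F5.
- CrCl2 in THF (Nozaki–Hiyama allylation, divalent chromium) converts the allylic chloride into an allyl–CrCl2 species whose γ-carbon C3 adds to the aldehyde under neutral conditions. This gives the homoallylic alcohol 13, where the route is rejoined; either C2 epimer serves.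

Step 8. Bond formation between a neopentyl-type enol carbon and a doubly ortho-substituted cation may be slow. The cation would then be lost by β-proton loss to the styrene complex, and the facial preference at C1 would erode.
Fallback: the nucleophile is changed to an enamine and the electrophile is pre-formed.
- From 3, pyrrolidine (K2CO3, toluene) gives the (E)-enamine F6.
- Acetate 10 is ionised with HBF4·OEt2 in CH2Cl2 at −78 °C to the chromium-stabilised cation tetrafluoroborate F7, to which F6 is added.
- The resulting iminium salt F8 is hydrolysed (aqueous NaOAc) to the complexed aldehyde 11, and air and light give 12.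

Step 2. Oxidation of a vinyl group on a quaternary carbon may be slow. Long exposure invites Markovnikov leakage to the methyl ketone and acid-induced cyclisation of the new aldehyde onto the isopropenyl group.
Fallback: from 2, rhodium-catalysed hydroboration (pinacolborane, RhCl(PPh3)3), which distinguishes mono- from 1,1-disubstituted alkenes, gives the pinacol boronate F9. Oxidation with NaBO3·4H2O gives the primary alcohol F10, and Dess–Martin periodinane returns to 3.

Step 12. Facial selectivity at the C4 methylene may be incomplete, and the peracid may attack the trimethoxyphenyl ring.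
Fallback: from 15 directly to 17 by hydrogen-atom-transfer hydration (Co(acac)2, PhSiH3, O2, i-PrOH). The tertiary C4 radical should be trapped by oxygen from the α face, away from the C10 methyl, and no peracid is used. No compound outside the list is formed.

Step 15. The second bromine–lithium exchange on an already anionic ring may be incomplete, or the dilithio species may pick up a proton, leading to mono-aldehyde mixtures.
Fallback: electrophilic formylation, from 17.
- TESOTf and 2,6-lutidine give the bis(triethylsilyl) ether F11.
- Rieche formylation (Cl2CHOMe, AgOTf, CH2Cl2, −78 °C) at the two activated positions gives the dialdehyde bis(triethylsilyl) ether F12.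
- HF·pyridine removes both silyl groups and rejoins the route at 21, bypassing 18–20.

Step 17. The third demethylation has to generate a triply charged phenoxide and may stall at a partly methylated stage, while the thiolate adds reversibly to the aldehydes at the temperature needed.
Fallback: chelation-directed Lewis-acid cleavage with the carbinols protected, from 20.
- Silylation of the C4 hydroxyl (TESOTf, 2,6-lutidine) gives F12.
- BCl3 (CH2Cl2, −78 → −20 °C) cleaves the three methoxy groups through boron chelates with the neighbouring formyl groups, giving the target's 4,11-bis(triethylsilyl) ether F13.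
- HF·pyridine then gives 22.

## Further compounds

F1 | step 9 | 15-chloro derivative of 2 (allylic chloride on the C5 isopropenyl group) | ClCC(=C)[C@@H]1C[C@H](C(C)(C)O[Si](CC)(CC)CC)CC[C@]1(C=C)C
F2 | step 9 | 15-chloro analogue of aldehyde 3 | ClCC(=C)[C@@H]1C[C@H](C(C)(C)O[Si](CC)(CC)CC)CC[C@]1(CC=O)C
F3 | step 9 | 15-chloro analogue of (Z)-silyl enol ether 4 | ClCC(=C)[C@@H]1C[C@H](C(C)(C)O[Si](CC)(CC)CC)CC[C@]1(/C=C\O[Si](C)(C)C(C)(C)C)C
F4 | step 9 | tricarbonylchromium complex of F5 | CC(C)C[C@H](c1c(OC)cc(OC)cc1OC)[C@H](C=O)[C@]1(C)CC[C@@H](C(C)(C)O[Si](CC)(CC)CC)C[C@H]1C(CCl)=C.[C-]#[O+].[C-]#[O+].[C-]#[O+].[Cr]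
F5 | step 9 | 15-chloro analogue of aldehyde 12 | CC(C)C[C@H](c1c(OC)cc(OC)cc1OC)[C@H](C=O)[C@]1(C)CC[C@@H](C(C)(C)O[Si](CC)(CC)CC)C[C@H]1C(CCl)=C
F6 | step 8 | (E)-pyrrolidine enamine of aldehyde 3 | C=C(C)[C@@H]1C[C@H](C(C)(C)O[Si](CC)(CC)CC)CC[C@]1(/C=C/N2CCCC2)C
F7 | step 8 | tricarbonylchromium-stabilised 3-methyl-1-(2,4,6-trimethoxyphenyl)butyl cation tetrafluoroborate (single rotamer from exo ionisation of 10; its planar chirality cannot be written in SMILES) | CC(C)C[CH+]c1c(OC)cc(OC)cc1OC.[C-]#[O+].[C-]#[O+].[C-]#[O+].[Cr].F[B-](F)(F)F
F8 | step 8 | pyrrolidinium (iminium) tetrafluoroborate of complexed aldehyde 11 | CC(C)C[C@H](c1c(OC)cc(OC)cc1OC)[C@H](C=[N+]2CCCC2)[C@]1(C)CC[C@@H](C(C)(C)O[Si](CC)(CC)CC)C[C@H]1C(C)=C.[C-]#[O+].[C-]#[O+].[C-]#[O+].[Cr].F[B-](F)(F)F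
F9 | step 2 | pinacol boronate from anti-Markovnikov hydroboration of the vinyl group of 2 | C=C(C)[C@@H]1C[C@H](C(C)(C)O[Si](CC)(CC)CC)CC[C@]1(CCB2OC(C)(C)C(C)(C)O2)C
F10 | step 2 | primary alcohol corresponding to aldehyde 3 | C=C(C)[C@@H]1C[C@H](C(C)(C)O[Si](CC)(CC)CC)CC[C@]1(CCO)C
F0 | step 12 | none | none
F11 | step 15 | 4,11-bis(triethylsilyl) ether of the diol corresponding to 17 | CC(C)C[C@H](c1c(OC)cc(OC)cc1OC)[C@@H]1CC[C@@](C)(O[Si](CC)(CC)CC)[C@@H]2C[C@H](C(C)(C)O[Si](CC)(CC)CC)CC[C@]21C
F12 | step 15 | 4,11-bis(triethylsilyl) ether of the target's tri-O-methyl ether | CC(C)C[C@H](c1c(OC)c(C=O)c(OC)c(C=O)c1OC)[C@@H]1CC[C@@](C)(O[Si](CC)(CC)CC)[C@@H]2C[C@H](C(C)(C)O[Si](CC)(CC)CC)CC[C@]21C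
F13 | step 17 | 4,11-bis(triethylsilyl) ether of the target | CC(C)C[C@H](c1c(O)c(C=O)c(O)c(C=O)c1O)[C@@H]1CC[C@@](C)(O[Si](CC)(CC)CC)[C@@H]2C[C@H](C(C)(C)O[Si](CC)(CC)CC)CC[C@]21C
A1 | alternative 1 | (4S)-3-methyl-4-[(1S)-3-methyl-1-(2,4,6-trimethoxyphenyl)butyl]cyclohex-2-enone (ring A enone) | CC(C)C[C@H](c1c(OC)cc(OC)cc1OC)[C@@H]1CCC(=O)C=C1C
A2 | alternative 1 | vinylmagnesium bromide | C=C[Mg]Br
A3 | alternative 1 | prenyl bromide | CC(C)=CCBr
A4 | alternative 1 | ring A ketone with C10 vinyl and methyl and C5 prenyl | CC(C)C[C@H](c1c(OC)cc(OC)cc1OC)[C@@H]1CCC(=O)[C@H](CC=C(C)C)[C@@]1(C)C=C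
A5 | alternative 2 | 2-chloro-4-methylphenol carrying at C3 a ketal-protected (E)-6-(methoxycarbonyloxy)hex-4-enoyl chain | COC(=O)OC/C=C/CCC1(OCCO1)c1c(Cl)c(O)ccc1C
A6 | alternative 2 | bicyclic cross-conjugated dienone with C1 vinyl and C10 methyl | C=C[C@@H]1CCC3(OCCO3)C2=C(Cl)C(=O)C=C[C@]21C
A7 | alternative 3 | ring A enone (C1=C10, C2 ketone) with the side chain on C1 | CC(C)C[C@H](c1c(OC)cc(OC)cc1OC)C1=C2CC[C@@H](C(C)(C)O[Si](CC)(CC)CC)C[C@H]2CCC1=O
A8 | alternative 3 | allene (propadiene) | C=C=C
A9 | alternative 3 | methylenecyclobutane photoadduct bridging C1 and C10 | CC(C)C[C@H](c1c(OC)cc(OC)cc1OC)[C@]12C(=C)C[C@]13CC[C@@H](C(C)(C)O[Si](CC)(CC)CC)C[C@H]3CCC2=O
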